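**Plan**

- Retrosynthesis: the six methoxymethyl ethers come off last. Before that, the C1–C(=O) and C2–O bonds of the central ring B are cut together, back to a C1–C2 aryne and butyric acid.
- Feature used: on ring B the butyryl carbon C1 and the hydroxyl carbon C2 are adjacent. C1 is flanked by the C6 oxygen, which polarises the aryne so that oxygen enters at C2 and acyl at C1. C2 is flanked by the C3 methylene arm to acetyl ring A; C4 (oxygen) and C5 (methylene arm to butyryl ring C) are spectators.
- Next the two aryl–CH2 bonds are cut (C3–CH2 to ring A, C5–CH2 to ring C, Suzuki–Miyaura), then the C1–Si, C5–Cl and C3–CH2B bonds of ring B (three directed lithiations).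
- Forward: rings A and C are each made from 2,4,6-trihydroxytoluene (acylation, acetalisation, O-methylation, bromination) and ring B from phloroglucinol. Ring A is joined at C3, ring C at C5, the C2 benzyl ether is changed into the triflate, butyric acid is inserted, and acid frees the seven phenols.
- No ring is formed (all three benzene rings are bought) and the target has no stereocentre, so no stereocontrol is needed.

Key step: step 19

Remark: ring B is numbered C1 (butyryl carbon) to C6; MOM = methoxymethyl, Bpin = 4,4,5,5-tetramethyl-1,3,2-dioxaborolan-2-yl, ArA = 3-acetyl-4-methoxy-2,6-bis(methoxymethoxy)-5-methylphenyl, ArC = 3-butanoyl-4-methoxy-2,6-bis(methoxymethoxy)-5-methylphenyl; exchanging the arms at C3 and C5 gives the same target, so only the placing of silicon next to the triflate matters; CH2(Bpin)2 and ClCH2Bpin are taken as purchasable.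

**Route**

Step 1
Reactants: 1 2,4,6-trihydroxytoluene
Product: 2 1-(2,4,6-trihydroxy-3-methylphenyl)ethanone
Conditions: AcCl, AlCl3, PhNO2/CH2Cl2, 0 °C to rt; aq HCl
Reagents that add atoms: acetyl chloride, CC(=O)Cl
Why: Friedel–Crafts acylation of the phloroglucinol-type ring, whose two free positions are equivalent, and the first acyl group deactivates the ring so that monoacylation should prevail.

Step 2
Reactants: 2 1-(2,4,6-trihydroxy-3-methylphenyl)ethanone
Product: 3 1-[2-hydroxy-4,6-bis(methoxymethoxy)-3-methylphenyl]ethanone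
Conditions: MOMCl (2.2 equiv), i-Pr2NEt, CH2Cl2, 0 °C
Reagents that add atoms: chloromethyl methyl ether, COCCl
Why: Base-mediated O-alkylation (acetal formation) should take the para hydroxyl and the less hindered of the two chelated ortho hydroxyls, leaving free the hydrogen-bonded hydroxyl wedged between acetyl and methyl, the pattern known from partial alkylation of C-methylphloroacetophenones.

Step 3
Reactants: 3 1-[2-hydroxy-4,6-bis(methoxymethoxy)-3-methylphenyl]ethanone
Product: 4 1-[2-methoxy-4,6-bis(methoxymethoxy)-3-methylphenyl]ethanone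
Conditions: MeI, K2CO3, DMF, 40 °C
Reagents that add atoms: iodomethane, CI
Why: Williamson O-methylation of the one remaining, chelated phenol places the methoxy group between methyl and acetyl as required for ring A.

Step 4
Reactants: 4 1-[2-methoxy-4,6-bis(methoxymethoxy)-3-methylphenyl]ethanone
Product: 5 1-[3-bromo-6-methoxy-2,4-bis(methoxymethoxy)-5-methylphenyl]ethanone
Conditions: NBS, MeCN, 0 °C
Reagents that add atoms: N-bromosuccinimide, O=C1CCC(=O)N1Br
Why: Electrophilic aromatic bromination at the only unsubstituted ring carbon, which lies ortho to two acetal oxygens and para to the methoxy group, so that ring substitution should outpace α-bromination of the twisted ketone.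

Step 5
Reactants: 1 2,4,6-trihydroxytoluene
Product: 6 1-(2,4,6-trihydroxy-3-methylphenyl)butan-1-one
Conditions: n-PrCOCl, AlCl3, PhNO2/CH2Cl2, 0 °C to rt; aq HCl
Reagents that add atoms: butanoyl chloride, CCCC(=O)Cl
Why: Friedel–Crafts acylation as in step 1, with the same control of monoacylation by deactivation.

Step 6
Reactants: 6 1-(2,4,6-trihydroxy-3-methylphenyl)butan-1-one
Product: 7 1-[2-hydroxy-4,6-bis(methoxymethoxy)-3-methylphenyl]butan-1-one
Conditions: MOMCl (2.2 equiv), i-Pr2NEt, CH2Cl2, 0 °C
Reagents that add atoms: chloromethyl methyl ether, COCCl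
Why: Regioselective O-alkylation as in step 2, the hydroxyl between butanoyl and methyl being chelated and the most hindered.

Step 7
Reactants: 7 1-[2-hydroxy-4,6-bis(methoxymethoxy)-3-methylphenyl]butan-1-one
Product: 8 1-[2-methoxy-4,6-bis(methoxymethoxy)-3-methylphenyl]butan-1-one
Conditions: MeI, K2CO3, DMF, 40 °C
Reagents that add atoms: iodomethane, CI
Why: Williamson O-methylation of the single free phenol, as in step 3.

Step 8
Reactants: 8 1-[2-methoxy-4,6-bis(methoxymethoxy)-3-methylphenyl]butan-1-one
Product: 9 1-[3-bromo-6-methoxy-2,4-bis(methoxymethoxy)-5-methylphenyl]butan-1-one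
Conditions: NBS, MeCN, 0 °C
Reagents that add atoms: N-bromosuccinimide, O=C1CCC(=O)N1Br
Why: Electrophilic aromatic bromination at the one free, doubly ortho-alkoxylated ring position, as in step 4.

Step 9
Reactants: 9 1-[3-bromo-6-methoxy-2,4-bis(methoxymethoxy)-5-methylphenyl]butan-1-one
Product: 10 1-{6-methoxy-2,4-bis(methoxymethoxy)-5-methyl-3-[(Bpin)methyl]phenyl}butan-1-one
Conditions: CH2(Bpin)2 (1.5 equiv), Pd[P(t-Bu)3]2 (5 mol %), aq KOH, dioxane, rt to 40 °C
Reagents that add atoms: bis(pinacolatoboryl)methane, CC1(C)OB(CB2OC(C)(C)C(C)(C)O2)OC1(C)C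
Why: Suzuki–Miyaura coupling of a geminal diborylmethane, in which the second boryl group accelerates transmetalation so that the reaction should stop at the benzylic boronate while the ketone is untouched.

Step 10
Reactants: 11 phloroglucinol
Product: 12 3,5-bis(methoxymethoxy)phenol
Conditions: MOMCl (2.0 equiv), i-Pr2NEt, THF, 0 °C to rt
Reagents that add atoms: chloromethyl methyl ether, COCCl
Why: O-alkylation under statistical control, from which the bis-ether should be separable from mono- and tris-ethers by chromatography.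

Step 11
Reactants: 12 3,5-bis(methoxymethoxy)phenol
Product: 13 1-(benzyloxy)-3,5-bis(methoxymethoxy)benzene
Conditions: BnBr, K2CO3, DMF, rt
Reagents that add atoms: benzyl bromide, BrCc1ccccc1
Why: Williamson etherification gives the future C2 oxygen of ring B a protecting group that is stable to alkyllithiums and aqueous base and is removable without acid or fluoride.

Step 12
Reactants: 13 1-(benzyloxy)-3,5-bis(methoxymethoxy)benzene
Product: 15 5-(benzyloxy)-2-chloro-1,3-bis(methoxymethoxy)benzene, via aryllithium 14 (not isolated)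
Conditions: n-BuLi, TMEDA, THF, 0 °C; then C2Cl6, −78 °C to rt
Reagents that add atoms: hexachloroethane, ClC(Cl)(Cl)C(Cl)(Cl)Cl
Why: Directed ortho-metalation should remove the proton between the two methoxymethoxy groups (double chelation, the benzyl ether being the weaker director) and hexachloroethane chlorinates the aryllithium, placing at C5 of ring B a halogen that survives the later alkyllithium steps.

Step 13
Reactants: 15 5-(benzyloxy)-2-chloro-1,3-bis(methoxymethoxy)benzene
Product: 17 [2-(benzyloxy)-5-chloro-4,6-bis(methoxymethoxy)phenyl]trimethylsilane, via aryllithium 16 (not isolated)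
Conditions: s-BuLi, TMEDA, THF, −78 °C; then Me3SiCl, −78 °C to rt
Reagents that add atoms: chlorotrimethylsilane, C[Si](C)(C)Cl
Why: Directed ortho-metalation at one of the two equivalent positions between the benzyloxy and a methoxymethoxy group followed by C-silylation, the aryl chloride having no ortho hydrogen and not exchanging with alkyllithium at this temperature.

Step 14
Reactants: 17 [2-(benzyloxy)-5-chloro-4,6-bis(methoxymethoxy)phenyl]trimethylsilane
Product: 20 [2-(benzyloxy)-5-chloro-4,6-bis(methoxymethoxy)-3-[(Bpin)methyl]phenyl]trimethylsilane, via aryllithium 18 (not isolated), via chloromethyl borate 19 (not isolated)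
Conditions: s-BuLi, TMEDA, THF, −78 °C; then ClCH2Bpin, −78 °C to rt
Reagents that add atoms: 2-(chloromethyl)-4,4,5,5-tetramethyl-1,3,2-dioxaborolane, ClCB1OC(C)(C)C(C)(C)O1
Why: Directed ortho-metalation of the last ring hydrogen followed by a Matteson homologation, in which the aryl group of the borate shifts from boron to carbon with loss of chloride to give the benzylic boronate at C3.

Step 15
Reactants: 20 [2-(benzyloxy)-5-chloro-4,6-bis(methoxymethoxy)-3-[(Bpin)methyl]phenyl]trimethylsilane; 5 1-[3-bromo-6-methoxy-2,4-bis(methoxymethoxy)-5-methylphenyl]ethanone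
Product: 21 [2-(benzyloxy)-5-chloro-4,6-bis(methoxymethoxy)-3-(ArA-methyl)phenyl]trimethylsilane
Conditions: Pd(OAc)2, SPhos, K3PO4, toluene/H2O, 80 °C
Reagents that add atoms: none
Why: sp3–sp2 Suzuki–Miyaura coupling in which the aryl bromide should undergo oxidative addition far faster than the hindered, electron-rich aryl chloride of 20, while ketone, acetals, benzyl ether and the C–Si bond tolerate aqueous phosphate.

Step 16
Reactants: 21 [2-(benzyloxy)-5-chloro-4,6-bis(methoxymethoxy)-3-(ArA-methyl)phenyl]trimethylsilane; 10 1-{6-methoxy-2,4-bis(methoxymethoxy)-5-methyl-3-[(Bpin)methyl]phenyl}butan-1-one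
Product: 22 [2-(benzyloxy)-4,6-bis(methoxymethoxy)-3-(ArA-methyl)-5-(ArC-methyl)phenyl]trimethylsilane
Conditions: Pd(OAc)2, XPhos, K3PO4, dioxane/H2O, 100 °C
Reagents that add atoms: none
Why: Suzuki–Miyaura coupling of an aryl chloride with a benzylic boronate, for which a bulky, electron-rich dialkylbiarylphosphine is chosen to force oxidative addition into the doubly ortho-alkoxylated C–Cl bond.

Step 17
Reactants: 22 [2-(benzyloxy)-4,6-bis(methoxymethoxy)-3-(ArA-methyl)-5-(ArC-methyl)phenyl]trimethylsilane
Product: 23 3,5-bis(methoxymethoxy)-6-(ArA-methyl)-4-(ArC-methyl)-2-(trimethylsilyl)phenol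
Conditions: H2 (1 atm), Pd/C (palladium on carbon), EtOAc, rt
Reagents that add atoms: none
Why: Hydrogenolysis of the benzyl aryl ether under neutral conditions should spare the acetals, the aryl–silicon bond, the hindered aryl ketones and the diarylmethane bridges.

Step 18
Reactants: 23 3,5-bis(methoxymethoxy)-6-(ArA-methyl)-4-(ArC-methyl)-2-(trimethylsilyl)phenol
Product: 24 3,5-bis(methoxymethoxy)-6-(ArA-methyl)-4-(ArC-methyl)-2-(trimethylsilyl)phenyl trifluoromethanesulfonate
Conditions: Tf2O, pyridine, CH2Cl2, 0 °C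
Reagents that add atoms: trifluoromethanesulfonic anhydride, O=S(=O)(OS(=O)(=O)C(F)(F)F)C(F)(F)F
Why: O-sulfonylation of the phenol gives the ortho-silylaryl triflate, the ketones not being converted into enol triflates with pyridine as base at this temperature.

Step 19
Reactants: 24 3,5-bis(methoxymethoxy)-6-(ArA-methyl)-4-(ArC-methyl)-2-(trimethylsilyl)phenyl trifluoromethanesulfonate; 25 butyric acid
Product: 28 1-[2-hydroxy-4,6-bis(methoxymethoxy)-3-(ArA-methyl)-5-(ArC-methyl)phenyl]butan-1-one, via aryne 26 (not isolated), via aryl caesium ester 27 (not isolated)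
Conditions: 25 (2 equiv), CsF (5 equiv), THF, 125 °C, sealed tube
Reagents that add atoms: none
Why: Fluoride attacks silicon at C1 and the resulting aryl anion expels triflate from C2 to give the C1–C2 aryne 26; caesium butyrate, formed from 25 and CsF, adds through oxygen to C2, the carbon remote from the C6 acetal oxygen, so that the negative charge develops at C1 beside that electron-withdrawing C–O bond (aryl caesium 27). The C1 carbanion then attacks the neighbouring ester carbonyl and the strained four-membered intermediate opens to the C1 butyryl ketone and the C2 phenoxide, which is protonated to 28. This is the known insertion of arynes into the C–O bond of carboxylic acids, an aryne O-arylation followed by an anionic Fries-type 1,3-acyl shift. No ring is closed and no stereocentre is formed. The step needs regioselective addition across the unsymmetrical aryne, which the inductive polarisation by the C6 methoxymethoxy group should secure against the steric bias of the C3 arm, and it needs the intermolecular capture and the acyl shift to outrun proton quench of 27 or attack by a neighbouring acetal oxygen, for which excess butyrate and the high temperature are chosen.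

Step 20
Reactants: 28 1-[2-hydroxy-4,6-bis(methoxymethoxy)-3-(ArA-methyl)-5-(ArC-methyl)phenyl]butan-1-one
Product: 29 agrimol F
Conditions: HCl (3 M), MeOH/THF, 50 °C
Reagents that add atoms: none
Why: Acid-catalysed acetal exchange with methanol should cleave all six methoxymethyl ethers while the aryl methyl ethers, the ketones and the methylene bridges are stable under these conditions.

**Compound list**

1 | 2,4,6-trihydroxytoluene | Cc1c(O)cc(O)cc1O | starting material
2 | 1-(2,4,6-trihydroxy-3-methylphenyl)ethanone | CC(=O)c1c(O)cc(O)c(C)c1O | intermediate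
3 | 1-[2-hydroxy-4,6-bis(methoxymethoxy)-3-methylphenyl]ethanone | CC(=O)c1c(O)c(C)c(OCOC)cc1OCOC | intermediate
4 | 1-[2-methoxy-4,6-bis(methoxymethoxy)-3-methylphenyl]ethanone | CC(=O)c1c(OC)c(C)c(OCOC)cc1OCOC | intermediate
5 | 1-[3-bromo-6-methoxy-2,4-bis(methoxymethoxy)-5-methylphenyl]ethanone (ring A bromide) | CC(=O)c1c(OC)c(C)c(OCOC)c(Br)c1OCOC | intermediate
6 | 1-(2,4,6-trihydroxy-3-methylphenyl)butan-1-one | CCCC(=O)c1c(O)cc(O)c(C)c1O | intermediate
7 | 1-[2-hydroxy-4,6-bis(methoxymethoxy)-3-methylphenyl]butan-1-one | CCCC(=O)c1c(O)c(C)c(OCOC)cc1OCOC | intermediate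
8 | 1-[2-methoxy-4,6-bis(methoxymethoxy)-3-methylphenyl]butan-1-one | CCCC(=O)c1c(OC)c(C)c(OCOC)cc1OCOC | intermediate
9 | 1-[3-bromo-6-methoxy-2,4-bis(methoxymethoxy)-5-methylphenyl]butan-1-one (ring C bromide) | CCCC(=O)c1c(OC)c(C)c(OCOC)c(Br)c1OCOC | intermediate
10 | 1-{6-methoxy-2,4-bis(methoxymethoxy)-5-methyl-3-[(4,4,5,5-tetramethyl-1,3,2-dioxaborolan-2-yl)methyl]phenyl}butan-1-one (ring C benzylboronate) | CCCC(=O)c1c(OC)c(C)c(OCOC)c(CB2OC(C)(C)C(C)(C)O2)c1OCOC | intermediate
11 | phloroglucinol | Oc1cc(O)cc(O)c1 | starting material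
12 | 3,5-bis(methoxymethoxy)phenol | COCOc1cc(O)cc(OCOC)c1 | intermediate
13 | 1-(benzyloxy)-3,5-bis(methoxymethoxy)benzene | COCOc1cc(OCc2ccccc2)cc(OCOC)c1 | intermediate
14 | [4-(benzyloxy)-2,6-bis(methoxymethoxy)phenyl]lithium (not isolated) | [Li]c1c(OCOC)cc(OCc2ccccc2)cc1OCOC | intermediate
15 | 5-(benzyloxy)-2-chloro-1,3-bis(methoxymethoxy)benzene | COCOc1cc(OCc2ccccc2)cc(OCOC)c1Cl | intermediate
16 | [2-(benzyloxy)-5-chloro-4,6-bis(methoxymethoxy)phenyl]lithium (not isolated) | [Li]c1c(OCc2ccccc2)cc(OCOC)c(Cl)c1OCOC | intermediate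
17 | [2-(benzyloxy)-5-chloro-4,6-bis(methoxymethoxy)phenyl]trimethylsilane | C[Si](C)(C)c1c(OCc2ccccc2)cc(OCOC)c(Cl)c1OCOC | intermediate
18 | [2-(benzyloxy)-5-chloro-4,6-bis(methoxymethoxy)-3-(trimethylsilyl)phenyl]lithium (not isolated) | C[Si](C)(C)c1c(OCc2ccccc2)c([Li])c(OCOC)c(Cl)c1OCOC | intermediate
19 | lithium [2-(benzyloxy)-5-chloro-4,6-bis(methoxymethoxy)-3-(trimethylsilyl)phenyl](chloromethyl)(pinacolato)borate (not isolated) | [Li+].ClC[B-]1(OC(C)(C)C(C)(C)O1)c1c(OCc2ccccc2)c([Si](C)(C)C)c(OCOC)c(Cl)c1OCOC | intermediate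
20 | [2-(benzyloxy)-5-chloro-4,6-bis(methoxymethoxy)-3-[(4,4,5,5-tetramethyl-1,3,2-dioxaborolan-2-yl)methyl]phenyl]trimethylsilane | C[Si](C)(C)c1c(OCc2ccccc2)c(CB2OC(C)(C)C(C)(C)O2)c(OCOC)c(Cl)c1OCOC | intermediate
21 | [2-(benzyloxy)-5-chloro-4,6-bis(methoxymethoxy)-3-(ArA-methyl)phenyl]trimethylsilane (ring B with C1 SiMe3, C2 OBn, C3 CH2–ring A, C4 OMOM, C5 Cl, C6 OMOM) | C[Si](C)(C)c1c(OCc2ccccc2)c(Cc2c(OCOC)c(C)c(OC)c(C(C)=O)c2OCOC)c(OCOC)c(Cl)c1OCOC | intermediate
22 | [2-(benzyloxy)-4,6-bis(methoxymethoxy)-3-(ArA-methyl)-5-(ArC-methyl)phenyl]trimethylsilane | C[Si](C)(C)c1c(OCc2ccccc2)c(Cc2c(OCOC)c(C)c(OC)c(C(C)=O)c2OCOC)c(OCOC)c(Cc2c(OCOC)c(C)c(OC)c(C(=O)CCC)c2OCOC)c1OCOC | intermediate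
23 | 3,5-bis(methoxymethoxy)-6-(ArA-methyl)-4-(ArC-methyl)-2-(trimethylsilyl)phenol | C[Si](C)(C)c1c(O)c(Cc2c(OCOC)c(C)c(OC)c(C(C)=O)c2OCOC)c(OCOC)c(Cc2c(OCOC)c(C)c(OC)c(C(=O)CCC)c2OCOC)c1OCOC | intermediate
24 | 3,5-bis(methoxymethoxy)-6-(ArA-methyl)-4-(ArC-methyl)-2-(trimethylsilyl)phenyl trifluoromethanesulfonate (ring B: C1 SiMe3, C2 OTf) | C[Si](C)(C)c1c(OS(=O)(=O)C(F)(F)F)c(Cc2c(OCOC)c(C)c(OC)c(C(C)=O)c2OCOC)c(OCOC)c(Cc2c(OCOC)c(C)c(OC)c(C(=O)CCC)c2OCOC)c1OCOC | intermediate
25 | butyric acid | CCCC(=O)O | starting material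
26 | 4,6-bis(methoxymethoxy)-3-(ArA-methyl)-5-(ArC-methyl)benzyne, the C1–C2 aryne of ring B (not isolated) | COCOC1=C(Cc2c(OCOC)c(C)c(OC)c(C(=O)CCC)c2OCOC)C(OCOC)=C(Cc2c(OCOC)c(C)c(OC)c(C(C)=O)c2OCOC)C#C1 | intermediate
27 | 2-caesio-3,5-bis(methoxymethoxy)-6-(ArA-methyl)-4-(ArC-methyl)phenyl butanoate (not isolated) | CCCC(=O)Oc1c(Cc2c(OCOC)c(C)c(OC)c(C(C)=O)c2OCOC)c(OCOC)c(Cc2c(OCOC)c(C)c(OC)c(C(=O)CCC)c2OCOC)c(OCOC)c1[Cs] | intermediate
28 | 1-[2-hydroxy-4,6-bis(methoxymethoxy)-3-(ArA-methyl)-5-(ArC-methyl)phenyl]butan-1-one (agrimol F hexakis(methoxymethyl) ether, free C2 hydroxyl) | CCCC(=O)c1c(O)c(Cc2c(OCOC)c(C)c(OC)c(C(C)=O)c2OCOC)c(OCOC)c(Cc2c(OCOC)c(C)c(OC)c(C(=O)CCC)c2OCOC)c1OCOC | intermediate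
29 | agrimol F | CCCC(=O)c1c(O)c(Cc2c(O)c(C)c(OC)c(C(C)=O)c2O)c(O)c(Cc2c(O)c(C)c(OC)c(C(=O)CCC)c2O)c1O | target

**Step count and risks**

Total: 20 steps. Longest linear sequence: 11 steps (steps 10 to 20, from phloroglucinol). The ring A branch (steps 1 to 4) joins at step 15 and the ring C branch (steps 5 to 9) at step 16.

Steps most likely to fail:

1. Step 19. The aryl anion may be protonated before the acyl shift (ester formation without ketone), the crowded aryne may be captured by an acetal oxygen of a neighbouring arm, or butyrate may add at C1 instead of C2. Fallback, from 23 back to 29 without an aryne: HCl in methanol removes the six acetals and, by ipso-protonation of the electron-rich ring, the silyl group, giving the heptaphenol 2,4-bis(arylmethyl)phloroglucinol F1. Friedel–Crafts C-acylation of F1 with butanoyl chloride and AlCl3 at the single unsubstituted carbon of ring B then gives 29.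

2. Step 16. Oxidative addition into the doubly ortho-alkoxylated C–Cl bond may be so slow that protodeboronation of the benzylic boronate takes over at the temperature required. Fallback, from 10 and 21 back to 22 by a base-free and water-free Negishi coupling: boronate 10 is oxidised (NaBO3, THF/H2O) to benzylic alcohol F2, Appel chlorination (PPh3, CCl4) gives benzylic chloride F3, and zinc insertion (Zn dust, LiCl, THF) gives benzylzinc chloride F4. F4 is coupled with 21 using [PdCl2(IPr)(3-chloropyridine)] in THF at rt to 50 °C to give 22.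

3. Step 14. Deprotonation may stray to the benzylic OCH2 of the benzyl ether, or the 1,2-shift of the very hindered aryl group from boron to carbon may stall. Fallback, from 17 back to 21 with reversed polarity at C3: aryllithium 18 is quenched with iodine to give aryl iodide F5, bromide 5 is converted as in step 9 into ring A benzylboronate F6, and a Suzuki–Miyaura coupling of F5 with F6 at the C–I bond (the chloride untouched) gives 21.

Further compounds
F1 | step 19 | 2-[(3-acetyl-2,6-dihydroxy-4-methoxy-5-methylphenyl)methyl]-4-[(3-butanoyl-2,6-dihydroxy-4-methoxy-5-methylphenyl)methyl]benzene-1,3,5-triol | Oc1cc(O)c(Cc2c(O)c(C)c(OC)c(C(C)=O)c2O)c(O)c1Cc1c(O)c(C)c(OC)c(C(=O)CCC)c1O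
F2 | step 16 | 1-[3-(hydroxymethyl)-6-methoxy-2,4-bis(methoxymethoxy)-5-methylphenyl]butan-1-one | CCCC(=O)c1c(OC)c(C)c(OCOC)c(CO)c1OCOC
F3 | step 16 | 1-[3-(chloromethyl)-6-methoxy-2,4-bis(methoxymethoxy)-5-methylphenyl]butan-1-one | CCCC(=O)c1c(OC)c(C)c(OCOC)c(CCl)c1OCOC
F4 | step 16 | {[3-butanoyl-4-methoxy-2,6-bis(methoxymethoxy)-5-methylphenyl]methyl}zinc chloride | CCCC(=O)c1c(OC)c(C)c(OCOC)c(C[Zn]Cl)c1OCOC
F5 | step 14 | [2-(benzyloxy)-5-chloro-3-iodo-4,6-bis(methoxymethoxy)phenyl]trimethylsilane | C[Si](C)(C)c1c(OCc2ccccc2)c(I)c(OCOC)c(Cl)c1OCOC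
F6 | step 14 | 1-{6-methoxy-2,4-bis(methoxymethoxy)-5-methyl-3-[(4,4,5,5-tetramethyl-1,3,2-dioxaborolan-2-yl)methyl]phenyl}ethanone | CC(=O)c1c(OC)c(C)c(OCOC)c(CB2OC(C)(C)C(C)(C)O2)c1OCOC
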